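Ring C of the upper unit (O1–C2–C3–C4–C4a–C8a) is opened at C3–C4 and O1–C2. This exploits that C4 sits ortho to the phenolic O1 on phloroglucinol ring A: ring A with O1 and C4 is a salicylaldehyde, and ring B with C2 and C3 is a cinnamaldehyde. An amine-catalysed domino oxa-Michael/aldol condensation of these two achiral, benzyl-protected aldehydes closes ring C at C3–C4 and sets C2 in one operation; the formyl group that makes C3 nucleophilic is then excised. A Prévost reaction places the gallate on C3, and C8 of benzylated (+)-catechin is attached at C4 last.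

Key step: step 3

Remark: the target is read as (−)-epigallocatechin 3-O-gallate-(4β→8)-(+)-catechin, upper unit (2R,3R,4R) with 2,3-cis-3,4-trans ring C, lower unit (2R,3S); flavan numbering is used for both units.
Remark: the (S)-configured catalyst in step 3 is chosen from the usual shielding model for diarylprolinol silyl ether iminium ions, which predicts the 2R product.

Step 1
Reactants: 1 2,4,6-trihydroxybenzaldehyde
Product: 2 2,4-bis(benzyloxy)-6-hydroxybenzaldehyde
Conditions: BnBr (2.1 equiv), K2CO3 (2.2 equiv), DMF, 0 °C to rt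
Reagents that add atoms: benzyl bromide, BrCc1ccccc1
Why: Williamson ether synthesis in which the 4-OH and one ortho-OH are alkylated while the remaining ortho-OH, held in a hydrogen bond to the formyl group, should stay free; no stereocenter is formed.

Step 2
Reactants: 3 3,4,5-tris(benzyloxy)benzaldehyde
Product: 4 (E)-3-[3,4,5-tris(benzyloxy)phenyl]prop-2-enal
Conditions: Ph3P=CHCHO (1.1 equiv), toluene, 80 °C
Reagents that add atoms: (triphenylphosphoranylidene)acetaldehyde, O=CC=P(c1ccccc1)(c1ccccc1)c1ccccc1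
Why: Wittig olefination with a stabilised ylide should give the E-enal; no stereocenter is formed.

Step 3
Reactants: 2 2,4-bis(benzyloxy)-6-hydroxybenzaldehyde; 4 (E)-3-[3,4,5-tris(benzyloxy)phenyl]prop-2-enal
Product: 6 (2R)-5,7-bis(benzyloxy)-2-[3,4,5-tris(benzyloxy)phenyl]-2H-chromene-3-carbaldehyde, via oxa-Michael adduct 5 (not isolated)
Conditions: (S)-2-[diphenyl(trimethylsilyloxy)methyl]pyrrolidine (20 mol %), 2-nitrobenzoic acid (20 mol %), 4 Å MS, toluene, rt
Reagents that add atoms: none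
Why: The amine condenses with enal 4 to an iminium ion, the phenol of 2 adds to its β-carbon (oxa-Michael, O1–C2), and the enamine carbon C3 so formed attacks the neighbouring formyl carbon C4 on ring A; loss of water and hydrolysis release the catalyst and enal 6. The closest known reaction type is the organocatalytic domino oxa-Michael/aldol condensation of salicylaldehydes with cinnamaldehydes under diarylprolinol silyl ether catalysis. Ring C closes at C3–C4 by a 6-(enolexo)-exo-trig aldol addition that dehydration to the conjugated enal makes irreversible. The only new stereocenter, C2, is set by the catalyst, whose diphenyl(silyloxy)methyl group shields one face of the E-iminium ion so that the phenol should add from the other face to give 2R. The step needs 1,4- over 1,2-addition of the phenol and aldol closure faster than retro-oxa-Michael erosion; the ortho relation of OH and CHO in 2 fixes the regiochemistry, and the acid cocatalyst with sieves drives the condensation. The formyl group left on C3 is the temporary activating group and is removed in step 4.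

Step 4
Reactants: 6 (2R)-5,7-bis(benzyloxy)-2-[3,4,5-tris(benzyloxy)phenyl]-2H-chromene-3-carbaldehyde
Product: 7 (2S)-5,7-bis(benzyloxy)-2-[3,4,5-tris(benzyloxy)phenyl]-2H-chromene
Conditions: RhCl(PPh3)3 (1.1 equiv), toluene, 95 °C, argon, dark
Reagents that add atoms: none
Why: Tsuji–Wilkinson decarbonylation (formyl C–H oxidative addition to monovalent rhodium, CO extrusion, C–H reductive elimination) should excise the formyl carbon with the C3=C4 double bond in place; C2 is untouched, and its descriptor changes only because C3 loses the formyl group.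

Step 5
Reactants: 7 (2S)-5,7-bis(benzyloxy)-2-[3,4,5-tris(benzyloxy)phenyl]-2H-chromene; 8 3,4,5-tris(benzyloxy)benzoic acid
Product: 11 (2R,3S,4S)-5,7-bis(benzyloxy)-2-[3,4,5-tris(benzyloxy)phenyl]chromane-3,4-diyl bis[3,4,5-tris(benzyloxy)benzoate], via trans-iodo ester 9 (not isolated), via dioxolanylium ion 10 (not isolated)
Conditions: 8 (2.2 equiv), Ag2O (1.1 equiv), 4 Å MS, toluene, rt, dark; I2 (1.05 equiv), 0 °C; then 7, 0 to 80 °C
Reagents that add atoms: none
Why: Prévost trans-diacyloxylation: the acyl hypoiodite should deliver iodine to C3 anti to the C2 aryl group, the first carboxylate opens the iodonium ion at benzylic C4, silver-assisted loss of iodide with backside participation of the C4 ester places the C3–O bond cis to the C2 aryl group (inversion at C3), and the second carboxylate opens the dioxolanylium ion at benzylic C4 from the opposite face (inversion at C4), so C3 and C4 are both set from C2 as 2,3-cis-3,4-trans.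

Step 6
Reactants: 12 (+)-catechin
Product: 13 (2R,3S)-5,7-bis(benzyloxy)-2-[3,4-bis(benzyloxy)phenyl]chroman-3-ol
Conditions: BnBr (4.4 equiv), K2CO3 (5 equiv), DMF, 0 °C to rt
Reagents that add atoms: benzyl bromide, BrCc1ccccc1
Why: Williamson ether synthesis in which only the four phenols are acidic enough to be alkylated under carbonate conditions, leaving the secondary 3-OH free; the two stereocenters come from the chiral pool and are untouched.

Step 7
Reactants: 11 (2R,3S,4S)-5,7-bis(benzyloxy)-2-[3,4,5-tris(benzyloxy)phenyl]chromane-3,4-diyl bis[3,4,5-tris(benzyloxy)benzoate]; 13 (2R,3S)-5,7-bis(benzyloxy)-2-[3,4-bis(benzyloxy)phenyl]chroman-3-ol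
Product: 15 (2R,3R,4R)-5,7-bis(benzyloxy)-4-[(2R,3S)-5,7-bis(benzyloxy)-2-[3,4-bis(benzyloxy)phenyl]-3-hydroxychroman-8-yl]-2-[3,4,5-tris(benzyloxy)phenyl]chroman-3-yl 3,4,5-tris(benzyloxy)benzoate, via flavan-4-yl cation 14 (not isolated)
Conditions: 13 (3 equiv), Me3SiOSO2CF3 (0.2 equiv), 4 Å MS, CH2Cl2, −78 to −40 °C; then Et3N
Reagents that add atoms: none
Why: Lewis-acid promoted Friedel–Crafts interflavan coupling: ionisation of the benzylic C4 ester, assisted by O1 and the 5- and 7-benzyloxy groups of ring A, gives the planar cation 14, and the most nucleophilic free position of 13, C8, should attack C4 on the face anti to the neighbouring 3-O-gallate, which sets C4 as 3,4-trans whatever the C4 configuration of 11.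

Step 8
Reactants: 15 (2R,3R,4R)-5,7-bis(benzyloxy)-4-[(2R,3S)-5,7-bis(benzyloxy)-2-[3,4-bis(benzyloxy)phenyl]-3-hydroxychroman-8-yl]-2-[3,4,5-tris(benzyloxy)phenyl]chroman-3-yl 3,4,5-tris(benzyloxy)benzoate
Product: 16 (2R,3R,4R)-4-[(2R,3S)-2-(3,4-dihydroxyphenyl)-3,5,7-trihydroxychroman-8-yl]-5,7-dihydroxy-2-(3,4,5-trihydroxyphenyl)chroman-3-yl 3,4,5-trihydroxybenzoate
Conditions: H2 (1 atm), Pd(OH)2/C, THF–MeOH–H2O, rt
Reagents that add atoms: none
Why: Hydrogenolysis should cleave all twelve benzyl ethers under neutral conditions that leave the gallate ester, the interflavan bond and all five stereocenters untouched.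

Compound list
1 | 2,4,6-trihydroxybenzaldehyde | O=Cc1c(O)cc(O)cc1O | starting material
2 | 2,4-bis(benzyloxy)-6-hydroxybenzaldehyde | O=Cc1c(O)cc(OCc2ccccc2)cc1OCc1ccccc1 | intermediate
3 | 3,4,5-tris(benzyloxy)benzaldehyde | O=Cc1cc(OCc2ccccc2)c(OCc2ccccc2)c(OCc2ccccc2)c1 | starting material
4 | (E)-3-[3,4,5-tris(benzyloxy)phenyl]prop-2-enal | O=C/C=C/c1cc(OCc2ccccc2)c(OCc2ccccc2)c(OCc2ccccc2)c1 | intermediate
5 | (3S)-3-[3,5-bis(benzyloxy)-2-formylphenoxy]-3-[3,4,5-tris(benzyloxy)phenyl]propanal, the oxa-Michael adduct (held in the flask as its enamine with the catalyst) | O=CC[C@H](Oc1cc(OCc2ccccc2)cc(OCc2ccccc2)c1C=O)c1cc(OCc2ccccc2)c(OCc2ccccc2)c(OCc2ccccc2)c1 | intermediate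
6 | (2R)-5,7-bis(benzyloxy)-2-[3,4,5-tris(benzyloxy)phenyl]-2H-chromene-3-carbaldehyde | O=CC1=Cc2c(OCc3ccccc3)cc(OCc3ccccc3)cc2O[C@@H]1c1cc(OCc2ccccc2)c(OCc2ccccc2)c(OCc2ccccc2)c1 | intermediate
7 | (2S)-5,7-bis(benzyloxy)-2-[3,4,5-tris(benzyloxy)phenyl]-2H-chromene | C1=Cc2c(OCc3ccccc3)cc(OCc3ccccc3)cc2O[C@@H]1c1cc(OCc2ccccc2)c(OCc2ccccc2)c(OCc2ccccc2)c1 | intermediate
8 | 3,4,5-tris(benzyloxy)benzoic acid | OC(=O)c1cc(OCc2ccccc2)c(OCc2ccccc2)c(OCc2ccccc2)c1 | starting material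
9 | (2R,3R,4R)-5,7-bis(benzyloxy)-3-iodo-2-[3,4,5-tris(benzyloxy)phenyl]chroman-4-yl 3,4,5-tris(benzyloxy)benzoate (iodine trans to the C2 aryl group, ester trans to iodine) | I[C@H]1[C@H](OC(=O)c2cc(OCc3ccccc3)c(OCc3ccccc3)c(OCc3ccccc3)c2)c2c(OCc3ccccc3)cc(OCc3ccccc3)cc2O[C@@H]1c1cc(OCc2ccccc2)c(OCc2ccccc2)c(OCc2ccccc2)c1 | intermediate
10 | cis-fused 2-[3,4,5-tris(benzyloxy)phenyl]-1,3-dioxolan-2-ylium ion bridging O3–C3–C4–O4 of the flavan on the face of the C2 aryl group | C1(c3cc(OCc4ccccc4)c(OCc4ccccc4)c(OCc4ccccc4)c3)=[O+][C@@H]2[C@H](O1)c1c(OCc3ccccc3)cc(OCc3ccccc3)cc1O[C@@H]2c1cc(OCc2ccccc2)c(OCc2ccccc2)c(OCc2ccccc2)c1 | intermediate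
11 | (2R,3S,4S)-5,7-bis(benzyloxy)-2-[3,4,5-tris(benzyloxy)phenyl]chromane-3,4-diyl bis[3,4,5-tris(benzyloxy)benzoate] (2,3-cis-3,4-trans) | O=C(O[C@@H]1[C@@H](OC(=O)c2cc(OCc3ccccc3)c(OCc3ccccc3)c(OCc3ccccc3)c2)c2c(OCc3ccccc3)cc(OCc3ccccc3)cc2O[C@@H]1c1cc(OCc2ccccc2)c(OCc2ccccc2)c(OCc2ccccc2)c1)c1cc(OCc2ccccc2)c(OCc2ccccc2)c(OCc2ccccc2)c1 | intermediate
12 | (+)-catechin, (2R,3S)-2-(3,4-dihydroxyphenyl)chromane-3,5,7-triol | O[C@H]1Cc2c(O)cc(O)cc2O[C@@H]1c1ccc(O)c(O)c1 | starting material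
13 | (2R,3S)-5,7-bis(benzyloxy)-2-[3,4-bis(benzyloxy)phenyl]chroman-3-ol (tetra-O-benzylcatechin) | O[C@H]1Cc2c(OCc3ccccc3)cc(OCc3ccccc3)cc2O[C@@H]1c1ccc(OCc2ccccc2)c(OCc2ccccc2)c1 | intermediate
14 | (2R,3R)-5,7-bis(benzyloxy)-3-{[3,4,5-tris(benzyloxy)benzoyl]oxy}-2-[3,4,5-tris(benzyloxy)phenyl]chroman-4-ylium, the C4 benzylic cation stabilised by the oxygen substituents of ring A | O=C(O[C@@H]1[CH+]c2c(OCc3ccccc3)cc(OCc3ccccc3)cc2O[C@@H]1c1cc(OCc2ccccc2)c(OCc2ccccc2)c(OCc2ccccc2)c1)c1cc(OCc2ccccc2)c(OCc2ccccc2)c(OCc2ccccc2)c1 | intermediate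
15 | (2R,3R,4R)-5,7-bis(benzyloxy)-4-[(2R,3S)-5,7-bis(benzyloxy)-2-[3,4-bis(benzyloxy)phenyl]-3-hydroxychroman-8-yl]-2-[3,4,5-tris(benzyloxy)phenyl]chroman-3-yl 3,4,5-tris(benzyloxy)benzoate (dodeca-O-benzyl target) | O=C(O[C@@H]1[C@@H](c2c(OCc4ccccc4)cc(OCc4ccccc4)c3c2O[C@H](c2ccc(OCc4ccccc4)c(OCc4ccccc4)c2)[C@@H](O)C3)c2c(OCc3ccccc3)cc(OCc3ccccc3)cc2O[C@@H]1c1cc(OCc2ccccc2)c(OCc2ccccc2)c(OCc2ccccc2)c1)c1cc(OCc2ccccc2)c(OCc2ccccc2)c(OCc2ccccc2)c1 | intermediate
16 | (2R,3R,4R)-4-[(2R,3S)-2-(3,4-dihydroxyphenyl)-3,5,7-trihydroxychroman-8-yl]-5,7-dihydroxy-2-(3,4,5-trihydroxyphenyl)chroman-3-yl 3,4,5-trihydroxybenzoate | O=C(O[C@@H]1[C@@H](c2c(O)cc(O)c3c2O[C@H](c2ccc(O)c(O)c2)[C@@H](O)C3)c2c(O)cc(O)cc2O[C@@H]1c1cc(O)c(O)c(O)c1)c1cc(O)c(O)c(O)c1 | target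

Total step count: 8. Longest linear sequence: 6 steps (steps 1, 3, 4, 5, 7, 8).

Steps most likely to fail

Step 3. The aldol closure onto the hindered, electron-rich formyl group flanked by two oxygen substituents may be slow, and reversible oxa-Michael addition may then erode the enantiopurity at C2. The fallback sets out from 2 and 4 and comes back at 7, closing the same C3–C4 bond by metathesis instead of aldol condensation. Aldehyde 2 is methylenated (Ph3P=CH2, THF) to 3,5-bis(benzyloxy)-2-vinylphenol F1. Enal 4 is reduced (NaBH4, CeCl3, MeOH, 0 °C) to (E)-3-[3,4,5-tris(benzyloxy)phenyl]prop-2-en-1-ol F2, which is converted (ClCO2Me, pyridine, CH2Cl2) into its methyl carbonate F3. Asymmetric allylic etherification of the lithium phenoxide of F1 with F3 ([Ir(cod)Cl]2, the enantiomer of O,O'-(1,1'-binaphthyl-2,2'-diyl)-N,N-bis(1-phenylethyl)phosphoramidite that delivers the S ether, THF, 50 °C) should give the branched (S)-1-aryl-allyl aryl ether F4. Ring-closing metathesis (second-generation Grubbs catalyst RuCl2(PCy3)(H2IMes)(=CHPh), CH2Cl2, 40 °C) then gives 7 without passing through 6.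

Step 5. Electrophilic iodination of ring A at C6 or C8, or oxidation of the flavene to the flavylium ion, may compete with addition across C3=C4. The silver-assisted displacement of iodide at C3, next to the ether carbon C2, may also stall or be diverted by a 1,2-shift of the C2 aryl group. The fallback sets out from 7 and comes back at 15. Hydroboration–oxidation (BH3·THF; then NaOH, H2O2) anti to the C2 aryl group should give the 2,3-trans alcohol (2R,3S)-5,7-bis(benzyloxy)-2-[3,4,5-tris(benzyloxy)phenyl]chroman-3-ol F5. Dess–Martin oxidation gives the flavan-3-one F6, and LiBH(s-Bu)3 (THF, −78 °C) should reduce it from the face opposite the aryl group to the 2,3-cis alcohol F7. Esterification with 8 (DCC, DMAP, CH2Cl2) gives the 3-O-gallate F8. Benzylic oxidation at C4 (DDQ, 2-ethoxyethanol, CH2Cl2) gives the 4-(2-ethoxyethoxy) derivative F9, which is coupled with 13 under the conditions of step 7 to give 15.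

Step 4. Thermal six-electron ring opening of the 2H-chromene, or rhodium hydride migration of the double bond to C2=C3, may scramble C2 at the temperature needed for CO extrusion. The fallback sets out from 6 and comes back at 15, removing the formyl carbon by rearrangement instead. Pinnick oxidation (NaClO2, NaH2PO4, 2-methyl-2-butene, t-BuOH–H2O) gives the 2H-chromene-3-carboxylic acid F10. Curtius rearrangement (DPPA, Et3N, toluene, 80 °C) and hydrolysis of the vinyl isocyanate (aqueous HCl, THF) should give the flavan-3-one F6. This is carried on through F7, F8 and F9 to 15 as described for step 5.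

Further compounds
F1 | step 3 | 3,5-bis(benzyloxy)-2-vinylphenol | C=Cc1c(O)cc(OCc2ccccc2)cc1OCc1ccccc1
F2 | step 3 | (E)-3-[3,4,5-tris(benzyloxy)phenyl]prop-2-en-1-ol | OC/C=C/c1cc(OCc2ccccc2)c(OCc2ccccc2)c(OCc2ccccc2)c1
F3 | step 3 | methyl (E)-3-[3,4,5-tris(benzyloxy)phenyl]prop-2-en-1-yl carbonate | COC(=O)OC/C=C/c1cc(OCc2ccccc2)c(OCc2ccccc2)c(OCc2ccccc2)c1
F4 | step 3 | (S)-1,5-bis(benzyloxy)-3-{1-[3,4,5-tris(benzyloxy)phenyl]prop-2-en-1-yloxy}-2-vinylbenzene | C=C[C@H](Oc1cc(OCc2ccccc2)cc(OCc2ccccc2)c1C=C)c1cc(OCc2ccccc2)c(OCc2ccccc2)c(OCc2ccccc2)c1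
F5 | step 5 | (2R,3S)-5,7-bis(benzyloxy)-2-[3,4,5-tris(benzyloxy)phenyl]chroman-3-ol (2,3-trans) | O[C@H]1Cc2c(OCc3ccccc3)cc(OCc3ccccc3)cc2O[C@@H]1c1cc(OCc2ccccc2)c(OCc2ccccc2)c(OCc2ccccc2)c1
F6 | step 5 | (2R)-5,7-bis(benzyloxy)-2-[3,4,5-tris(benzyloxy)phenyl]chroman-3-one | O=C1Cc2c(OCc3ccccc3)cc(OCc3ccccc3)cc2O[C@@H]1c1cc(OCc2ccccc2)c(OCc2ccccc2)c(OCc2ccccc2)c1
F7 | step 5 | (2R,3R)-5,7-bis(benzyloxy)-2-[3,4,5-tris(benzyloxy)phenyl]chroman-3-ol (2,3-cis) | O[C@@H]1Cc2c(OCc3ccccc3)cc(OCc3ccccc3)cc2O[C@@H]1c1cc(OCc2ccccc2)c(OCc2ccccc2)c(OCc2ccccc2)c1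
F8 | step 5 | (2R,3R)-5,7-bis(benzyloxy)-2-[3,4,5-tris(benzyloxy)phenyl]chroman-3-yl 3,4,5-tris(benzyloxy)benzoate | O=C(O[C@@H]1Cc2c(OCc3ccccc3)cc(OCc3ccccc3)cc2O[C@@H]1c1cc(OCc2ccccc2)c(OCc2ccccc2)c(OCc2ccccc2)c1)c1cc(OCc2ccccc2)c(OCc2ccccc2)c(OCc2ccccc2)c1
F9 | step 5 | (2R,3R,4S)-5,7-bis(benzyloxy)-4-(2-ethoxyethoxy)-2-[3,4,5-tris(benzyloxy)phenyl]chroman-3-yl 3,4,5-tris(benzyloxy)benzoate (2,3-cis-3,4-trans) | O=C(O[C@@H]1[C@@H](OCCOCC)c2c(OCc3ccccc3)cc(OCc3ccccc3)cc2O[C@@H]1c1cc(OCc2ccccc2)c(OCc2ccccc2)c(OCc2ccccc2)c1)c1cc(OCc2ccccc2)c(OCc2ccccc2)c(OCc2ccccc2)c1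
F10 | step 4 | (2R)-5,7-bis(benzyloxy)-2-[3,4,5-tris(benzyloxy)phenyl]-2H-chromene-3-carboxylic acid | OC(=O)C1=Cc2c(OCc3ccccc3)cc(OCc3ccccc3)cc2O[C@@H]1c1cc(OCc2ccccc2)c(OCc2ccccc2)c(OCc2ccccc2)c1
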